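**Remarks and assumptions**

- Atom labels C1–C17 are those of the target chain: C1 is the carboxyl carbon, C3 and C5 are the ring carbons, C7 is the chain stereocentre, C14–C17 is the diene.
- Assumption: (R)-citronellal of high enantiomeric purity is used; C7 is never α to a carbonyl group in the route, so its purity should be carried through unchanged.
- Assumption: the four diastereomers formed in step 14 can be separated at the stage of compound 20; compounds 20–27 are written as single isomers.
- The silyl group is tert-butyldiphenylsilyl. It gives the otherwise chromophore-free intermediates a UV handle for the HPLC separation on which the route depends.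

## The problem

Compound 27 is a C17 acid whose only ring is a 1,2-dioxolane made of C3, C4, C5 and two oxygen atoms. Both oxygen-bearing ring carbons are fully substituted: C3 carries a methyl group and the C2–C1 acetic acid arm, C5 a methyl group and the long chain. The chain runs unbranched from C6 to C17, with one methyl-bearing stereocentre at C7 and an (E,E)-1-phenylbuta-1,3-diene at C14–C17, so it can be built by ordinary olefinations as long as every reduction is finished before the peroxide exists. Three stereocentres are needed, C3 (S), C5 (R) and C7 (R). C7 is available from the chiral pool, but it sits one methylene away from C5 on a freely rotating chain and cannot be relied on to direct either ring centre; C3 and C5, which face each other across the ring with their methyl groups trans, are the only pair in which one centre could in principle control the other. The O–O bond will not survive hydrogenation, low-valent metals or hard carbanions; the β-peroxy carbonyl arm opens by a retro-oxa-Michael reaction, with loss of the C3 configuration, whenever C2 is enolised; and the diene is destroyed by oxygen- and selenium-centred radicals, by palladium-mediated oxidation and by hydrogenation. The feature that opens a short way to the ring is the C3–C4–C5 triad: two methyl-bearing tertiary carbons joined by one methylene and bridged by O–O. Replacing O–O by a C3–C5 bond gives a cyclopropane, and lowering the C2–C1 arm to a vinyl group gives a vinylcyclopropane, a substrate class that takes up O2 across exactly that bond in a radical chain.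

## Retrosynthesis

**Diene (27 ⇒ 24 + 25).** The C14=C15 bond is cut, giving the oxo acid 24 and diethyl cinnamylphosphonate 25, joined through the lithiated phosphonate 26. The diene is put on last because it would survive neither the oxygenation that makes the ring nor the oxidation that makes the acid. The cut removes the whole unsaturated end in one step. The forward reaction must give the E geometry at C14=C15 in the presence of a dialkyl peroxide and a free carboxyl group; the carboxylate formed in the flask cannot be deprotonated at C2, and this protects the ring. Compound 24 comes from the hydroxy acid 23 by oxidation, and 23 from the silyl ether 22 by desilylation.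

**Acid arm (22 ⇒ 21 ⇒ 20).** No skeletal bond is cut; C1 is taken down from the acid through the aldehyde 21 to the terminal carbon of the vinyl group in 20. A carboxyl-level arm carried through the ring formation would place a carbonyl group beside the reacting centre (as in the cationic routes discussed below). The vinyl group is in any case what the ring-forming step requires and regenerates. The forward sequence needs an anti-Markovnikov oxidation of a vinyl group on a fully substituted, oxygen-bearing carbon, then an aldehyde-to-acid oxidation under conditions that do not enolise C2.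

**Dioxolane (20 ⇒ 18 + 19).** Both C–O bonds of the ring (C3–O and C5–O) are cut and C3 is joined to C5, which leads to the vinylcyclopropane 18 and dioxygen 19. Cutting one C–O bond only would require a tertiary hydroperoxide or silyl peroxide to be built on the chain and carried through several steps. Cutting one C–C and one C–O bond leads to peroxycarbenium chemistry under a strong Lewis acid. The chosen cut brings in both oxygen atoms from O2 in one operation under neutral conditions, from a precursor that contains no peroxide. Compound 18 is much simpler than 20: its cyclopropane configuration is irrelevant, because the C3–C5 bond is broken and C5 becomes planar, so only C7 matters. The forward reaction must open the ring at C3–C5 rather than C3–C4. It creates C3 and C5 without stereocontrol, so 20 has to be isolated from three diastereomers.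

**Vinyl group (18 ⇒ 17 ⇒ 16 ⇒ 15).** The C1=C2 bond is cut by a Wittig disconnection to the aldehyde 17, which is reached from the ester 15 through the alcohol 16. These are oxidation-level adjustments on a neopentyl centre that cannot enolise. Nothing is asked beyond compatibility with the silyl ether.

**Cyclopropane (15 ⇒ 12 + 14).** The C3–C4 and C3–C5 bonds are cut, giving the 1,1-disubstituted alkene 12 and ethyl 2-diazopropanoate 14 (made in one step from ethyl 2-methylacetoacetate 13). The neighbouring cut, at C4–C3 and C4–C5 (methylene transfer to a tetrasubstituted allylic alcohol), is held in reserve. The chosen cut delivers C3 with its methyl group and C2 from a single reagent, and pairs an electron-rich alkene with an electrophilic carbenoid. Since any cyclopropane stereoisomer serves, the poor diastereocontrol of such additions costs nothing. The forward reaction must let carbenoid capture by the alkene outrun the 1,2-hydride shift in the carbenoid.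

**Chain (12 ⇒ 11 ⇒ 10 ⇒ 8 + 3).** The C5=CH2 bond is cut to the methyl ketone 11. The C10–C11 bond is traced to the alkene 10 and cut by a Wittig disconnection to the keto aldehyde 8 and the phosphonium salt 3 (through ylide 9); 3 comes from 4-bromobutan-1-ol 1 through the silyl ether 2. Placing this olefination and its hydrogenation here keeps all reductions ahead of the peroxide. The forward olefination must pick the aldehyde over the ketone in 8.

**Chiral pool (8 ⇒ 6 ⇒ 5 ⇒ 4).** The C10=C bond of 6 is cut by ozonolysis (through ozonide 7), and the C5 methyl group is cut back through the alcohol 5 to (R)-citronellal 4. The aldehyde carbon of 4 becomes C5, its stereocentre becomes C7 with the required configuration, and its isopropylidene end exposes C10. No stereocentre has to be made.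

## Roads not taken

**Alternative 1:** Peroxycarbenium–alkene annulation with the chain on the ketal.
- Cut: C4–C5 and C3–O.
- Forward key step: the chain ketone would be converted into the methyl triethylsilylperoxy ketal A2. SnCl4 at low temperature ionises A2 to the C5 peroxycarbenium ion, the CH2 terminus of methyl 3-methylbut-3-enoate A3 bonds to it, and the tertiary C3 cation is closed by the silylperoxy oxygen to give the ester A1.
- Merits: C1 arrives at the acid oxidation level, so no vinyl-to-acid sequence is needed. The ring is reached from the ketone in about three operations, where the present plan needs seven from 11 to 22. The union is convergent.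
- Weak points: A3 is an inductively deactivated π-nucleophile. The C3 cation is flanked by an acidic CH2CO2Me group, so proton loss competes with closure. Ketone-derived peroxycarbenium ions can rearrange by carbon-to-oxygen migration under the Lewis acid. C5 and C3 are both trigonal when their bonds form, so the same four diastereomers result.
- Comparison: in step count Alternative 1 is clearly better, and in stereocontrol the two are equal (neither has any). The present plan sets against this neutral conditions without a Lewis acid, a carbon skeleton complete before any peroxide exists, and ring-forming events that are all fast radical steps with no cation beside a carbonyl group. This chemistry is kept as the fallback for step 14.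

**Alternative 2:** Hydrogen-atom-transfer closure onto a pre-formed C3 peroxide.
- Cut: C5–O only.
- Forward key step: the precursor A5 carries a tertiary triethylsilyl peroxide at C3, whose configuration would come from a Sharpless asymmetric epoxidation, and a methylidene group on C5. A cobalt hydride made from the divalent cobalt complex Co(salen), N-fluoro-2,4,6-trimethylpyridinium tetrafluoroborate and PhSiH3 transfers hydrogen to the methylidene carbon, the tertiary C5 centre is oxidised, and the C3 silylperoxy oxygen captures it to give A4.
- Merits: it is the only route with reagent control of a ring stereocentre. C3 is fixed absolutely, so at most two isomers form, and C3 may bias C5 in the closure. The conditions are catalytic and mild.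
- Weak points: A5 is costly to make. It needs an asymmetric epoxidation, an oxygen-to-peroxide exchange at a tertiary carbon with a clean stereochemical course, a separate C4–C5 union with the chain, and a tertiary peroxide carried through several steps. A silylperoxy nucleophile is less documented in this closure than hydroxyl. The C3 substituents (methyl and a silyloxyethyl arm) differ little in size, so induction at C5 may be weak. The arm must be desilylated and raised two oxidation levels.
- Comparison: in stereocontrol Alternative 2 is superior, and if the C5 selectivity were high it would deliver more of the right isomer. The present plan sets against this a much shorter access to the ring precursor from the chiral pool alone, no peroxide before the ring-forming step, and a ring-forming reaction of an established type; it pays with a statistical loss at the separation.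

**Alternative 3:** Reversed annulation, small peroxycarbenium ion and chain-bearing alkene.
- Cut: C3–C4 and C5–O.
- Forward key step: SnCl4 ionises the small ketal A7 to the C3 peroxycarbenium ion, the CH2 carbon of the chain alkene A8 bonds to it, and the tertiary C5 cation is captured by the silylperoxy oxygen to give A6.
- Merits: A8 is a plain 1,1-dialkylethylene, the best nucleophile for such a cation. The route branches from the same type of alkene as the present route (12 is its tert-butyldiphenylsilyl analogue). The ring is made in one step, and the acid follows after deacetylation and oxidation.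
- Weak points: the C5 cation has β-hydrogens on three sides and can eliminate. The acetate carbonyl can intercept either cation. C5 is trigonal at ring closure, so four isomers form again. The arm is two oxidation levels low.
- Comparison: on step count Alternative 3 would be preferred, and stereochemically it is equal. The present plan sets against it the absence of cationic intermediates and Lewis acid, and the formation of both C–O bonds within one molecule from a stable precursor.

Key step: step 14

## Route

Step 1
Reactants: 1 4-bromobutan-1-ol
Product: 2 (4-bromobutoxy)(tert-butyl)diphenylsilane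
Conditions: TBDPSCl, imidazole, CH2Cl2, 0 °C → rt
Reagents that add atoms: tert-butyl(chloro)diphenylsilane, CC(C)(C)[Si](Cl)(c1ccccc1)c1ccccc1
Why: Imidazole-promoted silylation of a primary alcohol; run cold and without delay so that cyclisation of the bromo alcohol to tetrahydrofuran does not compete.

Step 2
Reactants: 2 (4-bromobutoxy)(tert-butyl)diphenylsilane
Product: 3 {4-[(tert-butyldiphenylsilyl)oxy]butyl}triphenylphosphonium bromide
Conditions: PPh3, MeCN, reflux
Reagents that add atoms: triphenylphosphine, c1ccc(cc1)P(c1ccccc1)c1ccccc1
Why: SN2 quaternisation of a phosphine by a primary bromide; the silyl ether is stable under these neutral conditions.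

Step 3
Reactants: 4 (R)-citronellal
Product: 5 (4R)-4,8-dimethylnon-7-en-2-ol (both C2 epimers)
Conditions: MeMgBr, Et2O, 0 °C; aqueous work-up
Reagents that add atoms: methylmagnesium bromide, C[Mg]Br
Why: Grignard addition to an aldehyde; the new carbinol centre is removed in step 4, and the existing stereocentre (the future C7) is β to the carbonyl and untouched.

Step 4
Reactants: 5 (4R)-4,8-dimethylnon-7-en-2-ol
Product: 6 (4R)-4,8-dimethylnon-7-en-2-one
Conditions: Dess–Martin periodinane, CH2Cl2, rt
Reagents that add atoms: none
Why: Dess–Martin oxidation of a secondary alcohol; the trisubstituted alkene is inert and the stereocentre β to the ketone cannot epimerise.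

Step 5
Reactants: 6 (4R)-4,8-dimethylnon-7-en-2-one
Product: 8 (4R)-4-methyl-6-oxoheptanal, via secondary ozonide 7 (not isolated)
Conditions: O3, CH2Cl2, −78 °C; then PPh3, −78 °C → rt
Reagents that add atoms: ozone, [O-][O+]=O
Why: Ozonolysis with reductive work-up (Criegee mechanism) cleaves the only C=C bond and leaves the ketone alone; 8 is a 1,6-keto aldehyde prone to aldol cyclisation and is used at once.

Step 6
Reactants: 3 {4-[(tert-butyldiphenylsilyl)oxy]butyl}triphenylphosphonium bromide; 8 (4R)-4-methyl-6-oxoheptanal
Product: 10 (4R,7Z)-11-[(tert-butyldiphenylsilyl)oxy]-4-methylundec-7-en-2-one, via phosphonium ylide 9 (not isolated)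
Conditions: 3 (1.05 equiv), NaN(SiMe3)2 (1.0 equiv), THF, −78 → 0 °C; then 8, −78 °C → rt
Reagents that add atoms: none
Why: Wittig olefination; a non-stabilised ylide adds to an aldehyde far faster than to a methyl ketone at −78 °C, and a slight deficit of base avoids enolisation. The alkene should be mainly Z, which is immaterial because it is hydrogenated in step 7.

Step 7
Reactants: 10 (4R,7Z)-11-[(tert-butyldiphenylsilyl)oxy]-4-methylundec-7-en-2-one
Product: 11 (4R)-11-[(tert-butyldiphenylsilyl)oxy]-4-methylundecan-2-one
Conditions: H2 (1 atm), 10% Pd/C, EtOAc, rt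
Reagents that add atoms: none
Why: Heterogeneous hydrogenation of a disubstituted alkene; ketone, silyl ether and arene rings are inert at 1 atm, and the step is placed here because no peroxide is present yet.

Step 8
Reactants: 11 (4R)-11-[(tert-butyldiphenylsilyl)oxy]-4-methylundecan-2-one
Product: 12 tert-butyl{[(8R)-8,10-dimethylundec-10-en-1-yl]oxy}diphenylsilane
Conditions: Ph3PCH3Br, KOtBu, THF, 0 °C → rt
Reagents that add atoms: methyltriphenylphosphonium bromide, [Br-].C[P+](c1ccccc1)(c1ccccc1)c1ccccc1
Why: Wittig methylenation of a methyl ketone; C7 is β to the carbonyl and is not touched.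

Step 9
Reactants: 13 ethyl 2-methylacetoacetate
Product: 14 ethyl 2-diazopropanoate
Conditions: 4-acetamidobenzenesulfonyl azide, DBU, MeCN, 0 °C → rt
Reagents that add atoms: 4-acetamidobenzenesulfonyl azide, CC(=O)Nc1ccc(cc1)S(=O)(=O)N=[N+]=[N-]
Why: Deacylative diazo transfer (Regitz type): the enolate of the 2-substituted acetoacetate adds to the azide and the acetyl group passes to the sulfonamide nitrogen, leaving the α-diazo ester, which is handled as a solution.

Step 10
Reactants: 12 tert-butyl{[(8R)-8,10-dimethylundec-10-en-1-yl]oxy}diphenylsilane; 14 ethyl 2-diazopropanoate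
Product: 15 ethyl 2-{(2R)-9-[(tert-butyldiphenylsilyl)oxy]-2-methylnonyl}-1,2-dimethylcyclopropane-1-carboxylate (mixture of cyclopropane stereoisomers)
Conditions: Rh2(O2CCPh3)4 (1 mol%), CH2Cl2, −78 °C, slow addition of 14 (3 equiv); → rt
Reagents that add atoms: none
Why: Rhodium-carbenoid cyclopropanation of an alkene with an α-alkyl-α-diazo ester; the bulky triphenylacetate ligands and the low temperature hold back the 1,2-hydride shift in the carbenoid, and the electron-rich 1,1-dialkylethylene is the only π-nucleophile present. The two new ring centres form as a mixture, which is accepted because the C3–C5 bond is broken in step 14.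

Step 11
Reactants: 15 ethyl 2-{(2R)-9-[(tert-butyldiphenylsilyl)oxy]-2-methylnonyl}-1,2-dimethylcyclopropane-1-carboxylate
Product: 16 (2-{(2R)-9-[(tert-butyldiphenylsilyl)oxy]-2-methylnonyl}-1,2-dimethylcyclopropyl)methanol
Conditions: i-Bu2AlH (2.5 equiv), CH2Cl2, −78 → 0 °C; aq. potassium sodium tartrate
Reagents that add atoms: none
Why: Aluminium hydride reduction of an ester to the primary alcohol; the silyl ether and the cyclopropane are inert.

Step 12
Reactants: 16 (2-{(2R)-9-[(tert-butyldiphenylsilyl)oxy]-2-methylnonyl}-1,2-dimethylcyclopropyl)methanol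
Product: 17 2-{(2R)-9-[(tert-butyldiphenylsilyl)oxy]-2-methylnonyl}-1,2-dimethylcyclopropane-1-carbaldehyde
Conditions: Dess–Martin periodinane, CH2Cl2, rt
Reagents that add atoms: none
Why: Dess–Martin oxidation of a primary alcohol; the aldehyde has a quaternary α-carbon and cannot enolise.

Step 13
Reactants: 17 2-{(2R)-9-[(tert-butyldiphenylsilyl)oxy]-2-methylnonyl}-1,2-dimethylcyclopropane-1-carbaldehyde
Product: 18 tert-butyl{[(8R)-9-(2-ethenyl-1,2-dimethylcyclopropyl)-8-methylnonyl]oxy}diphenylsilane (mixture of cyclopropane stereoisomers)
Conditions: Ph3PCH3Br, KOtBu, THF, 0 °C → rt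
Reagents that add atoms: methyltriphenylphosphonium bromide, [Br-].C[P+](c1ccccc1)(c1ccccc1)c1ccccc1
Why: Wittig methylenation of a non-enolisable neopentyl aldehyde.

Step 14
Reactants: 18 tert-butyl{[(8R)-9-(2-ethenyl-1,2-dimethylcyclopropyl)-8-methylnonyl]oxy}diphenylsilane; 19 dioxygen
Product: 20 (3S,5R)-5-{(2R)-9-[(tert-butyldiphenylsilyl)oxy]-2-methylnonyl}-3-ethenyl-3,5-dimethyl-1,2-dioxolane
Conditions: PhSeSePh (10 mol%), AIBN (10 mol%), O2 (1 atm), MeCN–CH2Cl2, 0 °C, hν (visible); silica chromatography, then HPLC
Reagents that add atoms: none
Why: Radical chain (3+2) annulation of a vinylcyclopropane with O2, the known selenyl-radical-catalysed route from vinylcyclopropanes to 3-vinyl-1,2-dioxolanes, applied here to a ring with two fully substituted carbons. PhSe•, formed by photolysis of PhSeSePh, adds reversibly to the vinyl terminus C1; the cyclopropylcarbinyl radical at C2 opens by cleavage of C3–C5, and the tertiary C5 radical is trapped by O2 (C5–O). The C5 peroxyl radical closes on C3 of the allyl selenide in a 5-exo-trig mode (C3–O, the dioxolane ring), and the C2 radical expels PhSe• by β-scission, which restores the vinyl group and carries the chain. The step needs regioselective ring opening and chemoselectivity: cleavage toward the tertiary C5 radical instead of the primary C4 radical is secured by the methyl and chain substituents on C5 and by the reversibility of the opening, and the vinyl group is the only π-bond in 18. Because C3–C5 is broken and C5 becomes planar, all stereoisomers of 18 converge on the same radicals. C5 is set when O2 meets that planar radical with no controlling element (C7 is acyclic and one methylene away), and C3 is set relative to C5 in a chair-like 5-exo transition state in which the methyl and CH2R groups on C5 are too alike in size for a dependable preference. Four diastereomers are therefore expected in comparable amounts; silica chromatography should separate the two ring series (methyl groups cis or trans), and HPLC with UV detection through the silyl chromophore should separate the two trans isomers, from which 20 is taken.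

Step 15
Reactants: 20 (3S,5R)-5-{(2R)-9-[(tert-butyldiphenylsilyl)oxy]-2-methylnonyl}-3-ethenyl-3,5-dimethyl-1,2-dioxolane; 19 dioxygen
Product: 21 2-[(3S,5R)-5-{(2R)-9-[(tert-butyldiphenylsilyl)oxy]-2-methylnonyl}-3,5-dimethyl-1,2-dioxolan-3-yl]acetaldehyde
Conditions: PdCl2(PhCN)2 (12 mol%), CuCl2·2H2O (12 mol%), AgNO2 (6 mol%), O2 (1 atm), t-BuOH–MeNO2 (15:1), rt
Reagents that add atoms: none
Why: Aldehyde-selective (anti-Markovnikov) Wacker-type oxidation with a nitrite co-catalyst; the fully substituted, oxygen-bearing allylic carbon C3 directs oxygen to the terminal carbon C1 by steric and inductive effects, as is known for vinyl groups on quaternary carbons. Crude 21 is taken straight into step 16, because a β-peroxy aldehyde can ring-open on enolisation.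

Step 16
Reactants: 21 2-[(3S,5R)-5-{(2R)-9-[(tert-butyldiphenylsilyl)oxy]-2-methylnonyl}-3,5-dimethyl-1,2-dioxolan-3-yl]acetaldehyde
Product: 22 2-[(3S,5R)-5-{(2R)-9-[(tert-butyldiphenylsilyl)oxy]-2-methylnonyl}-3,5-dimethyl-1,2-dioxolan-3-yl]acetic acid
Conditions: NaClO2, NaH2PO4, 2-methyl-2-butene, t-BuOH–H2O, 0 °C → rt
Reagents that add atoms: sodium chlorite, [Na+].[O-]Cl=O
Why: Pinnick oxidation in a weakly acidic buffer, where C2 is not enolised; 2-methyl-2-butene removes hypochlorous acid, and the peroxide and silyl ether are inert.

Step 17
Reactants: 22 2-[(3S,5R)-5-{(2R)-9-[(tert-butyldiphenylsilyl)oxy]-2-methylnonyl}-3,5-dimethyl-1,2-dioxolan-3-yl]acetic acid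
Product: 23 2-{(3S,5R)-5-[(2R)-9-hydroxy-2-methylnonyl]-3,5-dimethyl-1,2-dioxolan-3-yl}acetic acid
Conditions: Bu4NF (3 equiv), THF, 0 °C → rt; aq. citric acid
Reagents that add atoms: none
Why: Fluoride-induced desilylation; the acid is present as its carboxylate, which cannot be deprotonated at C2, so the dioxolane is not opened, and both peroxide carbons are tertiary and have no hydrogen to lose to base.

Step 18
Reactants: 23 2-{(3S,5R)-5-[(2R)-9-hydroxy-2-methylnonyl]-3,5-dimethyl-1,2-dioxolan-3-yl}acetic acid
Product: 24 2-{(3S,5R)-3,5-dimethyl-5-[(2R)-2-methyl-9-oxononyl]-1,2-dioxolan-3-yl}acetic acid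
Conditions: Dess–Martin periodinane, CH2Cl2, 0 °C → rt
Reagents that add atoms: none
Why: Dess–Martin oxidation of a primary alcohol; it tolerates a free carboxylic acid and a dialkyl peroxide, and C14 is too far from C1 for lactol formation.

Step 19
Reactants: 24 2-{(3S,5R)-3,5-dimethyl-5-[(2R)-2-methyl-9-oxononyl]-1,2-dioxolan-3-yl}acetic acid; 25 diethyl cinnamylphosphonate
Product: 27 2-{(3S,5R)-3,5-dimethyl-5-[(2R,9E,11E)-2-methyl-12-phenyldodeca-9,11-dien-1-yl]-1,2-dioxolan-3-yl}acetic acid, via lithiated phosphonate 26 (not isolated)
Conditions: 25 (2.5 equiv), n-BuLi (2.4 equiv), THF, −78 °C; then 24, −78 °C → rt; aq. citric acid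
Reagents that add atoms: none
Why: Horner–Wadsworth–Emmons olefination with an allylic phosphonate anion; the first equivalent turns the acid into its lithium carboxylate, which shields C2 from deprotonation, and the remainder adds to the aldehyde. Elimination of phosphate should give the E geometry at C14=C15, while the C16=C17 bond keeps the E geometry of 25.

## Compound list

1 | 4-bromobutan-1-ol | OCCCCBr | starting material
2 | (4-bromobutoxy)(tert-butyl)diphenylsilane | BrCCCCO[Si](c1ccccc1)(c1ccccc1)C(C)(C)C | intermediate
3 | {4-[(tert-butyldiphenylsilyl)oxy]butyl}triphenylphosphonium bromide | [Br-].CC(C)(C)[Si](OCCCC[P+](c1ccccc1)(c1ccccc1)c1ccccc1)(c1ccccc1)c1ccccc1 | intermediate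
4 | (R)-citronellal | C[C@H](CCC=C(C)C)CC=O | starting material
5 | (4R)-4,8-dimethylnon-7-en-2-ol (both C2 epimers) | C[C@H](CCC=C(C)C)CC(C)O | intermediate
6 | (4R)-4,8-dimethylnon-7-en-2-one | C[C@H](CCC=C(C)C)CC(C)=O | intermediate
7 | 3,3-dimethyl-5-[(3R)-3-methyl-5-oxohexyl]-1,2,4-trioxolane (secondary ozonide) | C[C@H](CCC1OOC(C)(C)O1)CC(C)=O | intermediate (not isolated)
8 | (4R)-4-methyl-6-oxoheptanal | C[C@H](CCC=O)CC(C)=O | intermediate
9 | {4-[(tert-butyldiphenylsilyl)oxy]butylidene}triphenylphosphorane | CC(C)(C)[Si](OCCCC=P(c1ccccc1)(c1ccccc1)c1ccccc1)(c1ccccc1)c1ccccc1 | intermediate (not isolated)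
10 | (4R,7Z)-11-[(tert-butyldiphenylsilyl)oxy]-4-methylundec-7-en-2-one | C[C@H](CC/C=C\CCCO[Si](c1ccccc1)(c1ccccc1)C(C)(C)C)CC(C)=O | intermediate
11 | (4R)-11-[(tert-butyldiphenylsilyl)oxy]-4-methylundecan-2-one | C[C@H](CCCCCCCO[Si](c1ccccc1)(c1ccccc1)C(C)(C)C)CC(C)=O | intermediate
12 | tert-butyl{[(8R)-8,10-dimethylundec-10-en-1-yl]oxy}diphenylsilane | C[C@H](CCCCCCCO[Si](c1ccccc1)(c1ccccc1)C(C)(C)C)CC(C)=C | intermediate
13 | ethyl 2-methylacetoacetate | CCOC(=O)C(C)C(C)=O | starting material
14 | ethyl 2-diazopropanoate | CCOC(=O)C(C)=[N+]=[N-] | intermediate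
15 | ethyl 2-{(2R)-9-[(tert-butyldiphenylsilyl)oxy]-2-methylnonyl}-1,2-dimethylcyclopropane-1-carboxylate (cyclopropane stereoisomers) | C[C@H](CCCCCCCO[Si](c1ccccc1)(c1ccccc1)C(C)(C)C)CC1(C)CC1(C)C(=O)OCC | intermediate
16 | (2-{(2R)-9-[(tert-butyldiphenylsilyl)oxy]-2-methylnonyl}-1,2-dimethylcyclopropyl)methanol (cyclopropane stereoisomers) | C[C@H](CCCCCCCO[Si](c1ccccc1)(c1ccccc1)C(C)(C)C)CC1(C)CC1(C)CO | intermediate
17 | 2-{(2R)-9-[(tert-butyldiphenylsilyl)oxy]-2-methylnonyl}-1,2-dimethylcyclopropane-1-carbaldehyde (cyclopropane stereoisomers) | C[C@H](CCCCCCCO[Si](c1ccccc1)(c1ccccc1)C(C)(C)C)CC1(C)CC1(C)C=O | intermediate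
18 | tert-butyl{[(8R)-9-(2-ethenyl-1,2-dimethylcyclopropyl)-8-methylnonyl]oxy}diphenylsilane (cyclopropane stereoisomers) | C[C@H](CCCCCCCO[Si](c1ccccc1)(c1ccccc1)C(C)(C)C)CC1(C)CC1(C)C=C | intermediate
19 | dioxygen | O=O | starting material
20 | (3S,5R)-5-{(2R)-9-[(tert-butyldiphenylsilyl)oxy]-2-methylnonyl}-3-ethenyl-3,5-dimethyl-1,2-dioxolane | C[C@H](CCCCCCCO[Si](c1ccccc1)(c1ccccc1)C(C)(C)C)C[C@]1(C)C[C@@](C)(C=C)OO1 | intermediate
21 | 2-[(3S,5R)-5-{(2R)-9-[(tert-butyldiphenylsilyl)oxy]-2-methylnonyl}-3,5-dimethyl-1,2-dioxolan-3-yl]acetaldehyde | C[C@H](CCCCCCCO[Si](c1ccccc1)(c1ccccc1)C(C)(C)C)C[C@]1(C)C[C@@](C)(CC=O)OO1 | intermediate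
22 | 2-[(3S,5R)-5-{(2R)-9-[(tert-butyldiphenylsilyl)oxy]-2-methylnonyl}-3,5-dimethyl-1,2-dioxolan-3-yl]acetic acid | C[C@H](CCCCCCCO[Si](c1ccccc1)(c1ccccc1)C(C)(C)C)C[C@]1(C)C[C@@](C)(CC(=O)O)OO1 | intermediate
23 | 2-{(3S,5R)-5-[(2R)-9-hydroxy-2-methylnonyl]-3,5-dimethyl-1,2-dioxolan-3-yl}acetic acid | C[C@H](CCCCCCCO)C[C@]1(C)C[C@@](C)(CC(=O)O)OO1 | intermediate
24 | 2-{(3S,5R)-3,5-dimethyl-5-[(2R)-2-methyl-9-oxononyl]-1,2-dioxolan-3-yl}acetic acid | C[C@H](CCCCCCC=O)C[C@]1(C)C[C@@](C)(CC(=O)O)OO1 | intermediate
25 | diethyl cinnamylphosphonate | CCOP(=O)(OCC)C/C=C/c1ccccc1 | starting material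
26 | lithiated diethyl cinnamylphosphonate | [Li+].CCOP(=O)(OCC)[CH-]/C=C/c1ccccc1 | intermediate (not isolated)
27 | 2-{(3S,5R)-3,5-dimethyl-5-[(2R,9E,11E)-2-methyl-12-phenyldodeca-9,11-dien-1-yl]-1,2-dioxolan-3-yl}acetic acid | C[C@H](CCCCCC/C=C/C=C/c1ccccc1)C[C@]1(C)C[C@@](C)(CC(=O)O)OO1 | target

## Step count and least certain steps

Total: 19 steps (steps 1–2 and step 9 prepare the two reagents 3 and 14). Longest linear sequence: 16 steps from (R)-citronellal 4 (steps 3–8 and 10–19).

**Step 14 (key step).** Two things can go wrong. Chain propagation may be inefficient at the doubly quaternary system, because the peroxyl radical has to close on an alkene carbon that already carries a methyl group, and a slow closure lets hydrogen abstraction by the peroxyl radical compete. Even with clean propagation, the lack of stereochemical bias at C5 and C3 spreads the material over four diastereomers, and resolution of the (3S,5R) isomer from its (3R,5S) partner, which differ only in the sense of the ring relative to C7, may be incomplete on achiral silica. A chiral stationary phase, which reads the ring configuration directly, or separation at the stage of acid 22, are the first remedies for the second problem.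

The fallback replaces the radical chain by Lewis-acid chemistry and sets out from alkene 12. Ozonolysis of 12 in methanol–CH2Cl2 at −78 °C should give the hydroperoxy ketal (4R)-11-[(tert-butyldiphenylsilyl)oxy]-2-methoxy-4-methylundecan-2-yl hydroperoxide F1. Silylation with Et3SiOTf and 2,6-lutidine gives the triethylsilyl peroxide F2. Treatment of F2 with SnCl4 and methyl 3-methylbut-3-enoate (A3) in CH2Cl2 at −78 °C (peroxycarbenium–alkene annulation) gives, after the same separation of diastereomers, the methyl ester methyl 2-[(3S,5R)-5-{(2R)-9-[(tert-butyldiphenylsilyl)oxy]-2-methylnonyl}-3,5-dimethyl-1,2-dioxolan-3-yl]acetate F3. Saponification with LiOH in THF–H2O at 0 °C rejoins the route at acid 22. This fallback does not cure the lack of stereocontrol, which both ring constructions share, but it is shorter and avoids steps 10–16.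

**Step 10.** The 1,2-hydride shift in the rhodium carbenoid and carbenoid dimerisation may outrun capture by the unactivated alkene, leaving 12 largely unconverted. The fallback changes the cyclopropane disconnection and sets out from ketone 11. Horner–Wadsworth–Emmons reaction with triethyl 2-phosphonopropionate and NaH in THF at reflux gives the tetrasubstituted enoate ethyl (5R)-12-[(tert-butyldiphenylsilyl)oxy]-2,3,5-trimethyldodec-2-enoate F4, whose E/Z ratio is immaterial. Reduction with i-Bu2AlH gives the allylic alcohol (5R)-12-[(tert-butyldiphenylsilyl)oxy]-2,3,5-trimethyldodec-2-en-1-ol F5. Hydroxyl-directed Simmons–Smith cyclopropanation (Et2Zn, CH2I2, CH2Cl2, 0 °C) rejoins the route at alcohol 16.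

**Step 15.** Zerovalent palladium formed in the catalytic cycle may ionise the allylic C3–O bond, or the alkylpalladium intermediate at C2 may eliminate the β-peroxy oxygen; either opens the ring. The β-peroxy aldehyde may also ring-open by enolisation and so lose the C3 configuration. The fallback avoids palladium and the free aldehyde and sets out from 20. Hydroboration with 9-BBN in THF and oxidation with NaBO3·4H2O gives the primary alcohol 2-[(3R,5R)-5-{(2R)-9-[(tert-butyldiphenylsilyl)oxy]-2-methylnonyl}-3,5-dimethyl-1,2-dioxolan-3-yl]ethan-1-ol F6; the C3 descriptor changes only because the arm now ranks below C4. Oxidation with catalytic TEMPO and PhI(OAc)2 in MeCN–H2O rejoins the route at acid 22.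

**Step 19.** The lithium carboxylate of 24 may aggregate or precipitate at low temperature and give incomplete olefination; the excess carbanion may attack the O–O bond; or the E selectivity at C14=C15 may erode. The fallback masks the acid and sets out from hydroxy acid 23. Esterification with Me3SiCHN2 in toluene–MeOH gives methyl 2-{(3S,5R)-5-[(2R)-9-hydroxy-2-methylnonyl]-3,5-dimethyl-1,2-dioxolan-3-yl}acetate F7. Dess–Martin oxidation gives the aldehyde methyl 2-{(3S,5R)-3,5-dimethyl-5-[(2R)-2-methyl-9-oxononyl]-1,2-dioxolan-3-yl}acetate F8. Olefination with 1.1 equivalents of 26 at −78 °C gives the methyl ester of the target, F9. Saponification with LiOH in THF–H2O at 0 °C rejoins the route at target 27; the olefination and saponification are kept cold so that the ester is not enolised at C2.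

## Further compounds

F1 | step 14 | (4R)-11-[(tert-butyldiphenylsilyl)oxy]-2-methoxy-4-methylundecan-2-yl hydroperoxide | C[C@H](CCCCCCCO[Si](c1ccccc1)(c1ccccc1)C(C)(C)C)CC(C)(OC)OO
F2 | step 14 | tert-butyl{[(8R)-10-methoxy-8-methyl-10-[(triethylsilyl)peroxy]undecyl]oxy}diphenylsilane | C[C@H](CCCCCCCO[Si](c1ccccc1)(c1ccccc1)C(C)(C)C)CC(C)(OC)OO[Si](CC)(CC)CC
F3 | step 14 | methyl 2-[(3S,5R)-5-{(2R)-9-[(tert-butyldiphenylsilyl)oxy]-2-methylnonyl}-3,5-dimethyl-1,2-dioxolan-3-yl]acetate | C[C@H](CCCCCCCO[Si](c1ccccc1)(c1ccccc1)C(C)(C)C)C[C@]1(C)C[C@@](C)(CC(=O)OC)OO1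
F4 | step 10 | ethyl (5R)-12-[(tert-butyldiphenylsilyl)oxy]-2,3,5-trimethyldodec-2-enoate (E/Z mixture) | C[C@H](CCCCCCCO[Si](c1ccccc1)(c1ccccc1)C(C)(C)C)CC(C)=C(C)C(=O)OCC
F5 | step 10 | (5R)-12-[(tert-butyldiphenylsilyl)oxy]-2,3,5-trimethyldodec-2-en-1-ol (E/Z mixture) | C[C@H](CCCCCCCO[Si](c1ccccc1)(c1ccccc1)C(C)(C)C)CC(C)=C(C)CO
F6 | step 15 | 2-[(3R,5R)-5-{(2R)-9-[(tert-butyldiphenylsilyl)oxy]-2-methylnonyl}-3,5-dimethyl-1,2-dioxolan-3-yl]ethan-1-ol | C[C@H](CCCCCCCO[Si](c1ccccc1)(c1ccccc1)C(C)(C)C)C[C@]1(C)C[C@@](C)(CCO)OO1
F7 | step 19 | methyl 2-{(3S,5R)-5-[(2R)-9-hydroxy-2-methylnonyl]-3,5-dimethyl-1,2-dioxolan-3-yl}acetate | C[C@H](CCCCCCCO)C[C@]1(C)C[C@@](C)(CC(=O)OC)OO1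
F8 | step 19 | methyl 2-{(3S,5R)-3,5-dimethyl-5-[(2R)-2-methyl-9-oxononyl]-1,2-dioxolan-3-yl}acetate | C[C@H](CCCCCCC=O)C[C@]1(C)C[C@@](C)(CC(=O)OC)OO1
F9 | step 19 | methyl 2-{(3S,5R)-3,5-dimethyl-5-[(2R,9E,11E)-2-methyl-12-phenyldodeca-9,11-dien-1-yl]-1,2-dioxolan-3-yl}acetate | C[C@H](CCCCCC/C=C/C=C/c1ccccc1)C[C@]1(C)C[C@@](C)(CC(=O)OC)OO1
A1 | alternative 1 | methyl 2-[(3S,5R)-3,5-dimethyl-5-{(2R)-2-methyl-9-[(triisopropylsilyl)oxy]nonyl}-1,2-dioxolan-3-yl]acetate | C[C@H](CCCCCCCO[Si](C(C)C)(C(C)C)C(C)C)C[C@]1(C)C[C@@](C)(CC(=O)OC)OO1
A2 | alternative 1 | triethyl{[(4R)-2-methoxy-4-methyl-11-[(triisopropylsilyl)oxy]undecan-2-yl]peroxy}silane | C[C@H](CCCCCCCO[Si](C(C)C)(C(C)C)C(C)C)CC(C)(OC)OO[Si](CC)(CC)CC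
A3 | alternative 1 | methyl 3-methylbut-3-enoate | C=C(C)CC(=O)OC
A4 | alternative 2 | 3,5-dimethyl-5-{(2R)-2-methyl-9-[(triisopropylsilyl)oxy]nonyl}-3-{2-[(triethylsilyl)oxy]ethyl}-1,2-dioxolane (ring centres as in 27) | C[C@H](CCCCCCCO[Si](C(C)C)(C(C)C)C(C)C)C[C@]1(C)C[C@@](C)(CCO[Si](CC)(CC)CC)OO1
A5 | alternative 2 | triethyl{[3,7-dimethyl-5-methylidene-1-[(triethylsilyl)oxy]-14-[(triisopropylsilyl)oxy]tetradecan-3-yl]peroxy}silane (C3 and C7 as in 27) | C[C@H](CCCCCCCO[Si](C(C)C)(C(C)C)C(C)C)CC(=C)C[C@@](C)(CCO[Si](CC)(CC)CC)OO[Si](CC)(CC)CC
A6 | alternative 3 | 2-[3,5-dimethyl-5-{(2R)-2-methyl-9-[(triisopropylsilyl)oxy]nonyl}-1,2-dioxolan-3-yl]ethyl acetate (ring centres as in 27) | C[C@H](CCCCCCCO[Si](C(C)C)(C(C)C)C(C)C)C[C@]1(C)C[C@@](C)(CCOC(C)=O)OO1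
A7 | alternative 3 | 3-methoxy-3-[(triethylsilyl)peroxy]butyl acetate | CC(=O)OCCC(C)(OC)OO[Si](CC)(CC)CC
A8 | alternative 3 | {[(8R)-8,10-dimethylundec-10-en-1-yl]oxy}triisopropylsilane | C[C@H](CCCCCCCO[Si](C(C)C)(C(C)C)C(C)C)CC(C)=C
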